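**Remarks on conventions and one assumption**

- Atom labels C1–C15 follow the germacrane skeleton of the target: C1 ketone, C2=C3 of the furanone (C3 carries the ring oxygen), C4=C5 alkene, C6 lactone carbinol, C7, C8 (isobutyrate), C9, C10 (quaternary, oxygen bridge), C11/C12/C13 lactone α-carbon, carbonyl and methylene, C14 methyl on C10, C15 hydroxymethyl on C4.
- TBS = tert-butyl(dimethyl)silyl, TMS = trimethylsilyl, PMB = 4-methoxybenzyl. "Fur" = (2S)-5-[(1Z)-3-(TBS-oxy)-1-iodoprop-1-en-2-yl]-2-methyl-3-oxo-2,3-dihydrofuran-2-yl, i.e. the furanone attached through C10.
- Assumption: 2-[(4-methoxybenzyl)oxy]acetaldehyde (25) is treated as a purchasable catalogue building block.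
- CIP remark: C7 is labelled S while C6 is a CH2O group (29, 31, 32) and R once C6 is a carbonyl or the ring carbinol (33–37); the arrangement in space is the same throughout.

## Analysis of the target

Compound 37 is a furanoheliangolide-type germacranolide. Its core is a ten-membered carbocycle (C1–C10) that is bridged twice: an oxygen links C3 and C10, so that O, C10, C1, C2 and C3 form a 3(2H)-furanone (a vinylogous ester), and C6–C7 carries a trans-fused α-methylene-γ-butyrolactone (O–C6, C7–C11, C12 carbonyl, C13 methylene). There are four stereocentres, 6R, 7R, 8R and 10S: H6 and H7 are trans, the C8 acyloxy group and the C6 branch are syn along C9–C8–C7–C11, and the oxygens on C8 and C10 are 1,3-syn along C7–C8–C9–C10–C1; C10 is quaternary and two carbons away from the nearest other stereocentre. The C4=C5 alkene is trisubstituted, cis within the ring (Z), cross-conjugated with the furanone, and bears the free C15 hydroxymethyl group. The sensitive functions are the α-methylene lactone (a Michael acceptor that base opens or isomerises), the C8 isobutyrate (a second ester that must survive every lactone-forming and deprotecting step) and the vinylogous ester. The difficulty lies in closing a strained ten-membered ring that contains a flat dienone unit and a cis alkene while the contiguous stereocentres C6–C8 sit next to an exocyclic acrylate, and in relating that triad to the remote C10. The plan rests on C6: it is at once the allylic carbon next to C5, the lactone carbinol and the neighbour of C7, so a C5 alkenyl iodide and a C6 aldehyde can be joined in one bond formation that closes the carbocycle, keeps the alkene geometry and creates the alkoxide that closes the lactone on C12.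

## Retrosynthetic reasoning

**37 from 36.** Only the O–Si bond at C15 is cut. The primary allylic alcohol is the one function that has to be masked up to the end, and a silyl ether can be removed under mild acidic, non-nucleophilic conditions that spare the methylene lactone and the isobutyrate.

**36 from 33.** The ring bond C5–C6 and the lactone bond O–C12 are cut together. C5–C6 is the one ring bond whose formation creates a single stereocentre (C6) directly next to an existing one (C7), uses an sp2 carbon whose geometry is already fixed, and delivers the C6 oxygen as a metal alkoxide five atoms from C12. Cutting C7–C8 instead would ask the ring closure to set two stereocentres, and cutting C4=C5 would mean making the cis trisubstituted alkene inside the strained ring. The gain is two rings and two bonds in one operation. Forward, alkenylchromium 34 must add to the aldehyde of 33 only, without base, with C7 steering the face, and alkoxide 35 must acylate on the methyl ester.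

**33 from 32, 31 and 29 with 30.** The labile aldehyde 33 is made last from primary alcohol 32, which comes from PMB ether 31 by a neutral oxidative deprotection that is orthogonal to the C15 silyl ether. The isobutyrate is put on by acylation of 29 with isobutyryl chloride 30 as soon as the C8 hydroxyl exists, because a free C8 hydroxyl could lactonise onto C12.

**29 from 23 and 27.** The C7–C8 bond is cut. Allyl bromide 27 carries C6, C7, C11, C12 and C13 with the acrylate already in place, so the α-methylene group never has to be installed by enolate chemistry on a lactone. Forward, a metal-mediated Barbier allylation must react at the γ-carbon and give the syn C7/C8 pair; its relation to C10 is not under substrate control, which is the weak point of the route before the ring closure. Bromide 27 goes back through allylic alcohol 26 to methyl acrylate 24 and aldehyde 25.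

**23 from 21.** The C8 aldehyde is hidden as the terminal alkene of an allyl group, which survives the base and oxidants used to build the furanone and is cleaved when needed.

**21 from 18, 17, and 9 with 15.** The O–C3 bond is cut by retro-cyclodehydration (through hemiketal 20 and hydroxy diketone 19) and the C2–C3 bond by a retro-aldol/oxidation (aldol 17 from enolate 16 of methyl ketone 9 and enal 15). This puts the strongly basic step on two small fragments, before any ester, acrylate or aldehyde is present.

**15 from 14, 13, 12, and 10 with 11.** The C4–C15 and C5–I bonds are cut in one iodide-triggered aldol of methyl propiolate 10 with formaldehyde 11, which fixes the Z geometry of the alkenyl iodide; protection, reduction and re-oxidation adjust C3 to the aldehyde.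

**9 from 8, 7, 5, 4, 2 and 1.** C10 is traced to a Sharpless epoxidation of methallyl alcohol 1. Epoxide 2 is opened with vinyl Grignard 3 (C8 and C9), the primary alcohol is oxidised (C1) and methyl Grignard 6 brings C2; oxidation and silylation give 9.

## Alternatives that were turned down

**Alternative 1:** Disconnection: C7–C11, with the future lactone carbon C12 carried as the CH2 of a propargyl ether on the C6 oxygen and C8 as one end of a C7–C8 epoxide. Forward key step: (C5H5)2TiCl (trivalent titanium, made from (C5H5)2TiCl2 and manganese) would open the epoxide homolytically at C7; the C7 radical would add 5-exo-dig to the alkyne and the alkenyl radical would be quenched. This gives the 3-methylenetetrahydrofuran A1 with the exocyclic C11=C13 alkene, the five-membered oxygen ring and a free C8 hydroxyl.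
- In its favour: C6 and C8 would come from reagent-controlled epoxy-alcohol chemistry and C7 would be set trans to the C6 substituent in the cyclic radical transition state. The C6–C8 triad is therefore better controlled than in the chosen route, whose Barbier step cannot relate C8 to C10. The conditions are neutral, no labile aldehyde is involved, and the C8 hydroxyl is freed exactly where the isobutyrate is needed.
- Against it: both epoxide carbons are secondary, so nothing in the substrate tells trivalent titanium to break C7–O rather than C8–O. The C7 radical is β to the C6 ether oxygen, so reduction to an alkyltitanium and β-alkoxide elimination compete with cyclisation. C12 arrives as an ether CH2 and must later be oxidised to the lactone carbonyl in a molecule with other allylic and benzylic C–H bonds. A1 contains neither C2–C4 nor the ten-membered ring.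
- Comparison: the key step builds one ring, one skeletal bond and one stereocentre and postpones the medium ring. The chosen step builds two rings and two bonds and leaves one deprotection, at the price of weaker control of C8.

**Alternative 2:** Disconnection: the two bonds at C3 (C2–C3 and C3–C4), with C3 supplied by carbon monoxide. Forward key step: with PdCl2(PPh3)2 and CuI under CO, zerovalent palladium would insert into a C4 alkenyl iodide, CO would insert, and the copper acetylide of a terminal C1≡C2 alkyne (a tertiary propargylic alcohol at C10) would be acylated. This gives the hydroxy ynone A2, from which the furanone follows by cycloisomerisation under gold or amine catalysis.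
- In its favour: it is the most convergent of the four plans. A2 holds every carbon of the ten-membered ring, and the furanone would form under far milder conditions than the enolate aldol, oxidation and acid treatment of the chosen route. On these points it is stronger.
- Against it: direct coupling without CO insertion competes. The half that carries C6 is a butenolide whose C6–H is allylic and γ to the lactone carbonyl, so the amine base of the coupling can epimerise C6 or drive the ring towards a hydroxyfuran. A2 has no ring and no C7 or C8 stereocentre, so a later C7–C8 closure would have to form the ten-membered ring and two stereocentres at once, with C8 again unrelated to C10 by any reagent.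
- Comparison: the chosen route is less convergent and longer before the closure. In exchange it fixes C7, C8 and C10 on open-chain intermediates, where diastereomers can be separated, and its ring closure sets only C6, next to C7.

**Alternative 3:** Disconnection: C1–C2 and O–C3, the 1,3-dioxygenated C1–C3 unit being hidden as an isoxazoline whose formation also closes the carbocycle. Forward key step: NaOCl would oxidise a C1 aldoxime to the nitrile oxide, which would add across the terminal C2=C3 alkene of a C2–C5 diene (carbon to C2, oxygen to C3) and give the isoxazoline-bridged ten-membered ring A3.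
- In its favour: the cycloaddition is irreversible and needs neither base nor metal, and its regiochemistry is the normal one for a monosubstituted alkene. The closure takes place far from C6–C8 and creates no lasting stereocentre (C3 becomes sp2), so it is free of the facial-selectivity question the chosen closure must answer. It also avoids the labile C6 aldehyde, since lactone and isobutyrate are already present in A3.
- Against it: ten-membered rings are the least favourable size for an intramolecular dipolar cycloaddition, and a slowly cyclising nitrile oxide next to quaternary C10 will dimerise to the furoxan. The internal C4=C5 alkene is a second dipolarophile. After closure the N–O bond must be reduced beside the C4=C5 alkene and two esters, and the β-hydroxy ketone oxidised and dehydrated to the furanone inside the strained ring. Because A3 has a saturated lactone without C13, the α-methylene group must come last by enolate chemistry in a molecule with an enolisable isobutyrate and an electrophilic furanone.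
- Comparison: at least four delicate steps follow the ring closure, against one deprotection in the chosen route, where furanone and acrylate are made on simple fragments before the ring exists.

Key step: step 21

## Route

**Step 1**
Reactants: 1 2-methylprop-2-en-1-ol (methallyl alcohol)
Product: 2 (R)-(2-methyloxiran-2-yl)methanol
Conditions: Ti(OiPr)4 (5 mol%), D-(−)-diisopropyl tartrate (6 mol%), cumene hydroperoxide, 4 Å MS, CH2Cl2, −20 °C
Reagents that add atoms: cumene hydroperoxide, CC(C)(OO)c1ccccc1
Why: Katsuki–Sharpless asymmetric epoxidation of a primary allylic alcohol; the D-(−)-tartrate titanium complex is the mirror image of the catalyst that gives (S)-epoxy alcohols of this type and should therefore give the (R)-epoxide, whose quaternary carbon becomes C10; cumene hydroperoxide eases isolation of the small water-soluble product.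

**Step 2**
Reactants: 2 (R)-(2-methyloxiran-2-yl)methanol; 3 vinylmagnesium bromide
Product: 4 (2S)-2-methylpent-4-ene-1,2-diol
Conditions: CH2=CHMgBr (3 equiv), CuI (10 mol%), THF, −30 → 0 °C
Reagents that add atoms: none
Why: Copper-catalysed Grignard opening of the epoxide at its unsubstituted CH2 carbon (SN2) after the first equivalent has deprotonated the hydroxyl; the quaternary stereocentre is not touched and the vinyl group brings C8 as a masked aldehyde.

**Step 3**
Reactants: 4 (2S)-2-methylpent-4-ene-1,2-diol
Product: 5 (2S)-2-hydroxy-2-methylpent-4-enal
Conditions: SO3·pyridine, DMSO, i-Pr2NEt, CH2Cl2, 0 °C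
Reagents that add atoms: none
Why: Parikh–Doering oxidation; only the primary hydroxyl can be oxidised and the α-carbon is quaternary, so nothing can epimerise; the volatile hydroxy aldehyde is used as a solution.

**Step 4**
Reactants: 5 (2S)-2-hydroxy-2-methylpent-4-enal; 6 methylmagnesium bromide
Product: 7 (3S)-3-methylhex-5-ene-2,3-diol (both C2 epimers)
Conditions: CH3MgBr (2.5 equiv), THF, −78 → 0 °C
Reagents that add atoms: none
Why: Grignard addition to the aldehyde brings in C2; the new carbinol centre forms as a mixture, which does not matter because it is oxidised in step 5.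

**Step 5**
Reactants: 7 (3S)-3-methylhex-5-ene-2,3-diol
Product: 8 (3S)-3-hydroxy-3-methylhex-5-en-2-one
Conditions: (COCl)2, DMSO, CH2Cl2, −78 °C; Et3N, → 0 °C
Reagents that add atoms: none
Why: Swern oxidation of the secondary hydroxyl of a secondary/tertiary 1,2-diol gives the α-hydroxy ketone; activated-sulfoxide oxidants do not cleave the glycol C–C bond.

**Step 6**
Reactants: 8 (3S)-3-hydroxy-3-methylhex-5-en-2-one
Product: 9 (3S)-3-methyl-3-[(trimethylsilyl)oxy]hex-5-en-2-one
Conditions: Me3SiCl, imidazole, DMF, 0 °C → rt
Reagents that add atoms: chlorotrimethylsilane, C[Si](C)(C)Cl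
Why: Silylation of the tertiary alcohol; the TMS ether keeps the hydroxyl out of the enolate step and is the most acid-labile silyl group later, so it can be removed in step 13 beside the C15 silyl ether.

**Step 7**
Reactants: 10 methyl propiolate; 11 formaldehyde (monomer from cracked paraformaldehyde)
Product: 12 methyl (2Z)-2-(hydroxymethyl)-3-iodoprop-2-enoate
Conditions: MgI2, CH2Cl2, 0 °C; then gaseous CH2O, −20 → 0 °C
Reagents that add atoms: magnesium iodide, I[Mg]I
Why: Iodide-triggered Baylis–Hillman-type (iodo-aldol) reaction: conjugate addition of iodide gives a magnesium β-iodo allenoate, which adds through C4 to formaldehyde on the side away from iodine, so that iodine ends cis to the ester (Z); this fixes the later C4=C5 geometry.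

**Step 8**
Reactants: 12 methyl (2Z)-2-(hydroxymethyl)-3-iodoprop-2-enoate
Product: 13 methyl (2Z)-2-[(TBS-oxy)methyl]-3-iodoprop-2-enoate
Conditions: t-BuMe2SiCl, imidazole, CH2Cl2, 0 °C
Reagents that add atoms: tert-butyl(chloro)dimethylsilane, CC(C)(C)[Si](C)(C)Cl
Why: Silyl protection of the C15 hydroxyl with a group that survives bases, oxidants and the chromium step and leaves with HF at the end.

**Step 9**
Reactants: 13 methyl (2Z)-2-[(TBS-oxy)methyl]-3-iodoprop-2-enoate
Product: 14 (2E)-2-[(TBS-oxy)methyl]-3-iodoprop-2-en-1-ol
Conditions: i-Bu2AlH (2.2 equiv), CH2Cl2, −78 °C; Rochelle salt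
Reagents that add atoms: none
Why: Reduction of the conjugated ester to the allylic alcohol at low temperature; the alkenyl iodide and its geometry are untouched (the label changes to E only because the CIP ranking changes).

**Step 10**
Reactants: 14 (2E)-2-[(TBS-oxy)methyl]-3-iodoprop-2-en-1-ol
Product: 15 (2Z)-2-[(TBS-oxy)methyl]-3-iodoprop-2-enal
Conditions: MnO2, CH2Cl2, rt, dark
Reagents that add atoms: none
Why: Allylic oxidation on MnO2 under neutral conditions; the enal is kept cold and dark and used directly, because β-iodo enals can isomerise.

**Step 11**
Reactants: 9 (3S)-3-methyl-3-[(trimethylsilyl)oxy]hex-5-en-2-one; 15 (2Z)-2-[(TBS-oxy)methyl]-3-iodoprop-2-enal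
Product: 17 (1Z,6S)-2-[(TBS-oxy)methyl]-3-hydroxy-1-iodo-6-methyl-6-[(trimethylsilyl)oxy]nona-1,8-dien-5-one (both C3 epimers), via lithium enolate 16 (not isolated)
Conditions: LiN(i-Pr)2, THF, −78 °C; then 15; AcOH, −78 °C
Reagents that add atoms: none
Why: Directed aldol addition: 9 has a single enolisable position (the methyl group), its lithium enolate adds 1,2 to the enal at −78 °C and the cold acetic acid quench prevents retro-aldol; the carbinol mixture is removed by the next oxidation.

**Step 12**
Reactants: 17 aldol adduct
Product: 18 (1Z,6S)-2-[(TBS-oxy)methyl]-1-iodo-6-methyl-6-[(trimethylsilyl)oxy]nona-1,8-diene-3,5-dione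
Conditions: Dess–Martin periodinane, NaHCO3, CH2Cl2, 0 °C → rt
Reagents that add atoms: none
Why: Dess–Martin oxidation of a β-hydroxy ketone to the 1,3-diketone under buffered conditions that leave both silyl ethers and the alkenyl iodide alone.

**Step 13**
Reactants: 18 silyloxy 1,3-diketone
Product: 21 (2S)-5-[(1Z)-3-(TBS-oxy)-1-iodoprop-1-en-2-yl]-2-methyl-2-(prop-2-en-1-yl)furan-3(2H)-one, via hydroxy diketone 19 (not isolated), via cyclic hemiketal 20 (not isolated)
Conditions: PPTS (cat.), MeOH–CH2Cl2, 0 °C → rt
Reagents that add atoms: none
Why: Acid-catalysed methanolysis of the tertiary TMS ether, 5-exo-trig hemiketalisation of the C10 hydroxyl onto the C3 carbonyl and dehydration to the vinylogous ester, the classical cyclodehydration of α′-hydroxy 1,3-diketones to 3(2H)-furanones; C10 is not involved and the primary TBS ether should survive the short exposure to PPTS.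

**Step 14**
Reactants: 21 allyl furanone
Product: 23 2-Fur-acetaldehyde, via vicinal diol 22 (not isolated)
Conditions: OsO4 (2 mol%), NMO, acetone–H2O, 0 °C → rt; then NaIO4, THF–H2O, 0 °C
Reagents that add atoms: N-methylmorpholine N-oxide, C[N+]1([O-])CCOCC1; water, O
Why: Upjohn dihydroxylation and periodate cleavage (Lemieux–Johnson-type): the monosubstituted, unconjugated alkene is the only electron-rich and unhindered alkene, while the furanone C2=C3 and the iodo-alkene are trisubstituted and conjugated to the carbonyl; neutral conditions avoid β-elimination of the furanone oxygen from the new aldehyde.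

**Step 15**
Reactants: 24 methyl acrylate; 25 2-[(4-methoxyphenyl)methoxy]acetaldehyde
Product: 26 methyl 3-hydroxy-4-[(4-methoxyphenyl)methoxy]-2-methylidenebutanoate (racemic)
Conditions: DABCO (0.5 equiv), neat in excess 24, rt
Reagents that add atoms: none
Why: Morita–Baylis–Hillman reaction; the stereocentre formed is lost in step 16.

**Step 16**
Reactants: 26 Baylis–Hillman alcohol
Product: 27 methyl (2Z)-2-(bromomethyl)-4-[(4-methoxyphenyl)methoxy]but-2-enoate
Conditions: NBS, Me2S, CH2Cl2, 0 °C → rt
Reagents that add atoms: N-bromosuccinimide, O=C1CCC(=O)N1Br
Why: Corey–Kim-type activation of the allylic alcohol and SN2′ attack of bromide, known for Baylis–Hillman alcohols, give the thermodynamically preferred trisubstituted (Z)-allyl bromide with the CH2OPMB group cis to CH2Br.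

**Step 17**
Reactants: 23 2-Fur-acetaldehyde; 27 (Z)-allyl bromide
Product: 29 methyl (3S,4R)-5-Fur-4-hydroxy-3-{[(4-methoxyphenyl)methoxy]methyl}-2-methylidenepentanoate, via allylindium reagent 28 (not isolated)
Conditions: In (powder), THF–H2O (1:1), rt
Reagents that add atoms: none
Why: Indium-mediated Barbier allylation: allylindium 28 reacts at its γ-carbon through a chair transition state in which the CH2OPMB group is cis to the CH2–In carbon and the aldehyde residue is equatorial, which gives the syn C7/C8 pair (7S,8R in 29, the arrangement of the target). The remote quaternary C10 is not expected to bias the aldehyde face, so the other syn adduct (7R,8S) should form alongside and is to be removed by chromatography; alkenyl iodide, furanone and silyl ether are inert to indium.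

**Step 18**
Reactants: 29 homoallylic alcohol; 30 isobutyryl chloride
Product: 31 methyl (3S,4R)-5-Fur-3-{[(4-methoxyphenyl)methoxy]methyl}-2-methylidene-4-[(2-methylpropanoyl)oxy]pentanoate
Conditions: pyridine, DMAP (cat.), CH2Cl2, 0 °C
Reagents that add atoms: none
Why: DMAP-catalysed acylation of the secondary C8 hydroxyl, done at once so that this hydroxyl cannot lactonise onto the C12 ester; no stereocentre is affected.

**Step 19**
Reactants: 31 PMB ether
Product: 32 methyl (3S,4R)-5-Fur-3-(hydroxymethyl)-2-methylidene-4-[(2-methylpropanoyl)oxy]pentanoate
Conditions: DDQ, CH2Cl2–pH 7 buffer, 0 °C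
Reagents that add atoms: none
Why: Oxidative cleavage of the PMB ether by DDQ at neutral pH, orthogonal to the C15 silyl ether and both esters; neutral, cold conditions and immediate use keep the free C6 hydroxyl from lactonising onto C12.

**Step 20**
Reactants: 32 primary alcohol
Product: 33 methyl (3R,4R)-5-Fur-3-formyl-2-methylidene-4-[(2-methylpropanoyl)oxy]pentanoate
Conditions: Dess–Martin periodinane, NaHCO3, CH2Cl2, 0 °C; used at once
Reagents that add atoms: none
Why: Buffered Dess–Martin oxidation is the mildest way to an α-branched, β,γ-unsaturated aldehyde with a β-acyloxy group: no base is present that could epimerise C7, move C11=C13 into conjugation or eliminate the isobutyrate.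

**Step 21**
Reactants: 33 seco aldehyde (Z)-alkenyl iodide
Product: 36 15-O-TBS ether of 37, via alkenylchromium species 34 (not isolated), via ring-closed chromium alkoxide 35 (not isolated)
Conditions: CrCl2 (8 equiv), NiCl2 (2 mol%), degassed DMSO–THF, 2 mM, slow addition of 33, rt; aqueous work-up, then silica gel (or PPTS)
Reagents that add atoms: none
Why: Nozaki–Hiyama–Kishi coupling run as a ring closure, the closest known reaction type being the intramolecular chromium/nickel-mediated addition of alkenyl iodides to aldehydes used for medium and large rings. Zerovalent nickel, formed from NiCl2 by CrCl2, inserts into the C5–I bond with retention and hands the alkenyl group to trivalent chromium, giving 34 with the Z geometry intact. 34 adds through C5 to the C6 aldehyde only, since alkenylchromium reagents leave ketones, esters and acrylates alone, and this forms C5–C6 and closes the ten-membered carbocycle by a 10-exo-trig carbonyl addition in a chain already bent by the cis C4=C5 alkene and the flat furanone. The new stereocentre C6 is controlled by C7: in the Felkin–Anh arrangement the C7–C8 bond, the bulkiest branch and the one that continues the ring, is anti to the incoming C5, C7–H flanks the nucleophile and the acrylate lies gauche to the carbonyl oxygen, which leads to 6R with H6 and H7 trans. In alkoxide 35 the C6 oxygen is therefore gauche to the acrylate and attacks the C12 methyl ester in a 5-exo-trig acyl substitution that closes the α-methylene lactone and releases methoxide; hydroxy ester that survives is closed on silica gel or with PPTS. The step needs aldehyde-over-carbonyl chemoselectivity (secured by organochromium reactivity), ring closure over intermolecular coupling (secured by 2 mM concentration and slow addition) and the absence of base (the medium is neutral), so that C7, the isobutyrate and the acrylate survive.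

**Step 22**
Reactants: 36 15-O-TBS ether of 37
Product: 37 CNP0176924.2
Conditions: HF·pyridine, pyridine, THF, 0 °C → rt
Reagents that add atoms: none
Why: Desilylation with buffered HF·pyridine; the conditions are neither basic nor nucleophilic, so the α-methylene lactone, the isobutyrate and the furanone are left alone.

## Compound list

1 | 2-methylprop-2-en-1-ol (methallyl alcohol) | CC(=C)CO | starting material
2 | (R)-(2-methyloxiran-2-yl)methanol | OC[C@]1(C)CO1 | intermediate
3 | vinylmagnesium bromide | C=C[Mg]Br | starting material
4 | (2S)-2-methylpent-4-ene-1,2-diol | OC[C@](C)(CC=C)O | intermediate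
5 | (2S)-2-hydroxy-2-methylpent-4-enal | O=C[C@](C)(CC=C)O | intermediate
6 | methylmagnesium bromide | C[Mg]Br | starting material
7 | (3S)-3-methylhex-5-ene-2,3-diol, both C2 epimers | CC(O)[C@](C)(CC=C)O | intermediate
8 | (3S)-3-hydroxy-3-methylhex-5-en-2-one | CC(=O)[C@](C)(CC=C)O | intermediate
9 | (3S)-3-methyl-3-[(trimethylsilyl)oxy]hex-5-en-2-one | CC(=O)[C@](C)(CC=C)O[Si](C)(C)C | intermediate
10 | methyl propiolate | C#CC(=O)OC | starting material
11 | formaldehyde | C=O | starting material
12 | methyl (2Z)-2-(hydroxymethyl)-3-iodoprop-2-enoate | I/C=C(/CO)C(=O)OC | intermediate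
13 | methyl (2Z)-2-[(TBS-oxy)methyl]-3-iodoprop-2-enoate | I/C=C(/CO[Si](C)(C)C(C)(C)C)C(=O)OC | intermediate
14 | (2E)-2-[(TBS-oxy)methyl]-3-iodoprop-2-en-1-ol | I/C=C(/CO[Si](C)(C)C(C)(C)C)CO | intermediate
15 | (2Z)-2-[(TBS-oxy)methyl]-3-iodoprop-2-enal | I/C=C(/CO[Si](C)(C)C(C)(C)C)C=O | intermediate
16 | lithium enolate of 9 (lithium on oxygen, C1=C2 enolate) | [Li]OC(=C)[C@](C)(CC=C)O[Si](C)(C)C | intermediate
17 | (1Z,6S)-2-[(TBS-oxy)methyl]-3-hydroxy-1-iodo-6-methyl-6-[(trimethylsilyl)oxy]nona-1,8-dien-5-one, both C3 epimers | I/C=C(/CO[Si](C)(C)C(C)(C)C)C(O)CC(=O)[C@](C)(CC=C)O[Si](C)(C)C | intermediate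
18 | (1Z,6S)-2-[(TBS-oxy)methyl]-1-iodo-6-methyl-6-[(trimethylsilyl)oxy]nona-1,8-diene-3,5-dione | I/C=C(/CO[Si](C)(C)C(C)(C)C)C(=O)CC(=O)[C@](C)(CC=C)O[Si](C)(C)C | intermediate
19 | (1Z,6S)-2-[(TBS-oxy)methyl]-6-hydroxy-1-iodo-6-methylnona-1,8-diene-3,5-dione | I/C=C(/CO[Si](C)(C)C(C)(C)C)C(=O)CC(=O)[C@](C)(CC=C)O | intermediate
20 | (2S)-5-hydroxy-5-[(1Z)-3-(TBS-oxy)-1-iodoprop-1-en-2-yl]-2-methyl-2-(prop-2-en-1-yl)oxolan-3-one, both C5 epimers | I/C=C(/CO[Si](C)(C)C(C)(C)C)C1(O)CC(=O)[C@](C)(CC=C)O1 | intermediate
21 | (2S)-5-[(1Z)-3-(TBS-oxy)-1-iodoprop-1-en-2-yl]-2-methyl-2-(prop-2-en-1-yl)furan-3(2H)-one | I/C=C(/CO[Si](C)(C)C(C)(C)C)C1=CC(=O)[C@](C)(CC=C)O1 | intermediate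
22 | 3-Fur-propane-1,2-diol, both carbinol epimers | I/C=C(/CO[Si](C)(C)C(C)(C)C)C1=CC(=O)[C@](C)(CC(O)CO)O1 | intermediate
23 | 2-Fur-acetaldehyde | I/C=C(/CO[Si](C)(C)C(C)(C)C)C1=CC(=O)[C@](C)(CC=O)O1 | intermediate
24 | methyl acrylate | C=CC(=O)OC | starting material
25 | 2-[(4-methoxyphenyl)methoxy]acetaldehyde | O=CCOCc1ccc(OC)cc1 | starting material
26 | methyl 3-hydroxy-4-[(4-methoxyphenyl)methoxy]-2-methylidenebutanoate (racemic) | C=C(C(=O)OC)C(O)COCc1ccc(OC)cc1 | intermediate
27 | methyl (2Z)-2-(bromomethyl)-4-[(4-methoxyphenyl)methoxy]but-2-enoate | COC(=O)/C(CBr)=C/COCc1ccc(OC)cc1 | intermediate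
28 | allylindium reagent from 27 (monovalent indium on the former CH2Br carbon) | COC(=O)/C(C[In])=C/COCc1ccc(OC)cc1 | intermediate
29 | methyl (3S,4R)-5-Fur-4-hydroxy-3-{[(4-methoxyphenyl)methoxy]methyl}-2-methylidenepentanoate | I/C=C(/CO[Si](C)(C)C(C)(C)C)C1=CC(=O)[C@](C)(C[C@@H](O)[C@@H](C(=C)C(=O)OC)COCc2ccc(OC)cc2)O1 | intermediate
30 | isobutyryl chloride (2-methylpropanoyl chloride) | CC(C)C(=O)Cl | starting material
31 | methyl (3S,4R)-5-Fur-3-{[(4-methoxyphenyl)methoxy]methyl}-2-methylidene-4-[(2-methylpropanoyl)oxy]pentanoate | I/C=C(/CO[Si](C)(C)C(C)(C)C)C1=CC(=O)[C@](C)(C[C@@H](OC(=O)C(C)C)[C@@H](C(=C)C(=O)OC)COCc2ccc(OC)cc2)O1 | intermediate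
32 | methyl (3S,4R)-5-Fur-3-(hydroxymethyl)-2-methylidene-4-[(2-methylpropanoyl)oxy]pentanoate | I/C=C(/CO[Si](C)(C)C(C)(C)C)C1=CC(=O)[C@](C)(C[C@@H](OC(=O)C(C)C)[C@@H](C(=C)C(=O)OC)CO)O1 | intermediate
33 | methyl (3R,4R)-5-Fur-3-formyl-2-methylidene-4-[(2-methylpropanoyl)oxy]pentanoate | I/C=C(/CO[Si](C)(C)C(C)(C)C)C1=CC(=O)[C@](C)(C[C@@H](OC(=O)C(C)C)[C@@H](C(=C)C(=O)OC)C=O)O1 | intermediate
34 | alkenylchromium dichloride derived from 33 (trivalent chromium in place of iodine, Z retained) | Cl[Cr](Cl)/C=C(/CO[Si](C)(C)C(C)(C)C)C1=CC(=O)[C@](C)(C[C@@H](OC(=O)C(C)C)[C@@H](C(=C)C(=O)OC)C=O)O1 | intermediate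
35 | ring-closed C6 chromium alkoxide (ten-membered carbocycle, 6R, methyl ester still open) | COC(=O)C(=C)[C@H]1[C@H](O[Cr](Cl)Cl)/C=C(/CO[Si](C)(C)C(C)(C)C)C2=CC(=O)[C@](C)(C[C@H]1OC(=O)C(C)C)O2 | intermediate
36 | (4Z,6R,7R,8R,10S)-15-(TBS-oxy)-8-[(2-methylpropanoyl)oxy]-1-oxo-3,10-epoxygermacra-2,4,11(13)-trien-12,6-olide | C=C1C(=O)O[C@@H]2/C=C(/CO[Si](C)(C)C(C)(C)C)C3=CC(=O)[C@](C)(C[C@@H](OC(=O)C(C)C)[C@@H]12)O3 | intermediate
37 | CNP0176924.2, (4Z,6R,7R,8R,10S)-15-hydroxy-8-[(2-methylpropanoyl)oxy]-1-oxo-3,10-epoxygermacra-2,4,11(13)-trien-12,6-olide | C=C1C(=O)O[C@@H]2/C=C(/CO)C3=CC(=O)[C@](C)(C[C@@H](OC(=O)C(C)C)[C@@H]12)O3 | target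

## Step count and risk

Total step count: 22. Longest linear sequence: 16 steps from 1 (steps 1–6, 11–14, 17–22); the side branches are steps 7–10 (from 10) and steps 15–16 (from 24).

Least certain steps:

**Step 21 (key step).** What may go wrong:
- Addition of the alkenylchromium to the other face of the C6 aldehyde, if the macrocyclic transition state does not follow the Felkin–Anh arrangement; this would end in the cis-fused lactone.
- Protodeiodination or intermolecular coupling at the dilution a ten-membered ring needs.
- Decay of 33 before it reacts: loss of configuration at C7, shift of C11=C13 into conjugation, or elimination of the isobutyrate.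

Fallback: the setting of C6 is separated from the ring closure. It sets out from 33 and closes the same C5–C6 bond under the manganese-driven catalytic chromium protocol (CrCl2 cat., NiCl2 cat., Mn, Me3SiCl). There the chromium alkoxide is silylated as it forms, so lactonisation cannot occur and both C6 epimers are kept as the ring-closed C6 trimethylsilyl ether F1. Citric acid in methanol frees the ring-closed hydroxy ester F2, and buffered Dess–Martin oxidation gives the ten-membered C6 ketone F3. Reduction with the appropriate enantiomer of 2-methyl-CBS-oxazaborolidine and catecholborane at −78 °C sets 6R under reagent control and gives the (6R)-hydroxy ester F4; which catalyst enantiomer is the right one depends on whether the alkenyl flank acts as the large group, and the vinylogous ester carbonyl of the furanone is not reduced. PPTS then closes the lactone, which comes back to the route at 36.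

**Step 17.** What may go wrong: lack of facial control by the remote C10, so that about equal amounts of the two syn adducts form and half of the advanced aldehyde is lost; lactonisation of the C8 hydroxyl onto C12 during work-up.

Fallback: stereocontrol is moved from the substrate to the reagent. It sets out from 23 and 27 and uses a chromium-mediated 2-(alkoxycarbonyl)allylation with nickel-free CrCl2 bound to a chiral oxazoline–sulfonamide or bis(oxazolinyl)carbazole ligand, in THF with an amine base. The allylchromium reagent again reacts through a chair transition state (syn pair), and the ligand enantiomer that directs the allyl group to the Si face of the aldehyde is used. The alkenyl iodide is inert to divalent chromium in the absence of nickel. The fallback comes back at 29 and makes no compound outside the list (F0).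

**Step 19.** What may go wrong: lactonisation of the free C6 hydroxyl onto the C12 methyl ester (a five-membered ring), which would take C6 out of the route.

Fallback: C6 is carried at the aldehyde oxidation level from the start, so no free C6 alcohol ever exists. It sets out from 24: Morita–Baylis–Hillman reaction with 2,2-dimethoxyacetaldehyde F5 gives methyl 3-hydroxy-4,4-dimethoxy-2-methylidenebutanoate F6, and NBS/Me2S gives methyl (2Z)-2-(bromomethyl)-4,4-dimethoxybut-2-enoate F7. Indium Barbier reaction of F7 with 23 gives the syn adduct with C6 as a dimethyl acetal, F8, and acylation with 30 gives the isobutyrate acetal F9. Non-aqueous acetal cleavage (Et3SiOTf, 2,4,6-collidine, CH2Cl2, 0 °C, then water), which spares silyl ethers and esters, comes back to the route at 33.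

**Step 7.** What may go wrong: polymerisation of formaldehyde or slow trapping of the magnesium allenoate, which leads to simple protonation and to erosion of the alkene geometry by reversible iodide addition.

Fallback: the two events are separated. It sets out from 10: Me3SiI in CH2Cl2 at −78 °C gives the silyl allenyl ketene acetal 3-iodo-1-methoxy-1-[(trimethylsilyl)oxy]propa-1,2-diene F10, which is then used in a Mukaiyama-type hydroxymethylation with 11 under BF3·OEt2 at −78 °C. Attack again occurs anti to iodine, and the fallback comes back at 12.

## Further compounds

F1 | step 21 | ring-closed C6 trimethylsilyl ether of the ten-membered hydroxy ester (both C6 epimers) | COC(=O)C(=C)[C@H]1C(O[Si](C)(C)C)/C=C(/CO[Si](C)(C)C(C)(C)C)C2=CC(=O)[C@](C)(C[C@H]1OC(=O)C(C)C)O2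
F2 | step 21 | ring-closed ten-membered C6 hydroxy methyl ester (both C6 epimers) | COC(=O)C(=C)[C@H]1C(O)/C=C(/CO[Si](C)(C)C(C)(C)C)C2=CC(=O)[C@](C)(C[C@H]1OC(=O)C(C)C)O2
F3 | step 21 | ring-closed ten-membered C6 ketone | COC(=O)C(=C)[C@H]1C(=O)/C=C(/CO[Si](C)(C)C(C)(C)C)C2=CC(=O)[C@](C)(C[C@H]1OC(=O)C(C)C)O2
F4 | step 21 | ring-closed (6R)-hydroxy methyl ester | COC(=O)C(=C)[C@H]1[C@H](O)/C=C(/CO[Si](C)(C)C(C)(C)C)C2=CC(=O)[C@](C)(C[C@H]1OC(=O)C(C)C)O2
F0 | step 17 | none | none
F5 | step 19 | 2,2-dimethoxyacetaldehyde | O=CC(OC)OC
F6 | step 19 | methyl 3-hydroxy-4,4-dimethoxy-2-methylidenebutanoate | C=C(C(=O)OC)C(O)C(OC)OC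
F7 | step 19 | methyl (2Z)-2-(bromomethyl)-4,4-dimethoxybut-2-enoate | COC(=O)/C(CBr)=C/C(OC)OC
F8 | step 19 | methyl 5-Fur-3-(dimethoxymethyl)-4-hydroxy-2-methylidenepentanoate (syn adduct, stereocentres as in 29) | I/C=C(/CO[Si](C)(C)C(C)(C)C)C1=CC(=O)[C@](C)(C[C@@H](O)[C@@H](C(=C)C(=O)OC)C(OC)OC)O1
F9 | step 19 | methyl 5-Fur-3-(dimethoxymethyl)-2-methylidene-4-[(2-methylpropanoyl)oxy]pentanoate (stereocentres as in 31) | I/C=C(/CO[Si](C)(C)C(C)(C)C)C1=CC(=O)[C@](C)(C[C@@H](OC(=O)C(C)C)[C@@H](C(=C)C(=O)OC)C(OC)OC)O1
F10 | step 7 | 3-iodo-1-methoxy-1-[(trimethylsilyl)oxy]propa-1,2-diene | COC(O[Si](C)(C)C)=C=CI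
A1 | alternative 1 | 3-methylenetetrahydrofuran with a C6 vinyl group, free C8 hydroxyl, C10 triethylsilyl ether and C1 PMB ether | C=C1CO[C@H](C=C)[C@H]1[C@H](O)C[C@](C)(O[Si](CC)(CC)CC)COCc2ccc(OC)cc2
A2 | alternative 2 | cross-conjugated 4-hydroxy-2-ynone joining the butenolide half and the C8 acetal half | O=C1O[C@H](/C=C(/CO[Si](C)(C)C(C)(C)C)C(=O)C#C[C@@](C)(O)CC(OC)OC)C=C1COCc2ccc(OC)cc2
A3 | alternative 3 | isoxazoline-bridged ten-membered carbocycle with saturated lactone | C1C(=O)O[C@@H]2/C=C(/CO[Si](C)(C)C(C)(C)C)[C@@H]3CC(=NO3)[C@@](C)(O[Si](CC)(CC)CC)C[C@@H](OC(=O)C(C)C)[C@@H]12
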